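A bench chemist reaches for the warmest bath first; test that habit on these flasks.

    crystals ⇌ target, rate k1*(cs1 - [target]) while solid is left; crystals form when [target] > cs1 (cs1 = 23 mM, k1 = 1.57 min⁻¹)
    starting material + protic impurity → quenched substrate (k2 = 4.96 M⁻¹ min⁻¹, Ea2 = 55.0 kJ mol⁻¹)
    starting material + coupling partner → intermediate + released group (k3 = 11.1 M⁻¹ min⁻¹, Ea3 = 54.0 kJ mol⁻¹)
    intermediate ⇌ target (K4 = 2.39, k4 = 0.554 min⁻¹, Ea4 = 89.0 kJ mol⁻¹, ΔH4 = −32.0 kJ mol⁻¹)
    solid substrate ⇌ starting material, rate k5*(cs5 - [starting material]) while solid is left; crystals form when [starting material] > cs5 (cs5 = 11 mM, k5 = 0.0247 min⁻¹)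
    intermediate ⇌ isomer of the product (K6 = 64.6, k6 = 0.348 min⁻¹, Ea6 = 85.0 kJ mol⁻¹, ΔH6 = −12.0 kJ mol⁻¹)
    (constants at 40 °C)

the same everywhere: solid substrate 0.063 M; coupling partner 0.0378 M; protic impurity 3.15 mM; time 2.5 h
- alder: temperature −20 °C
- maple: temperature 10 °C
- larch: temperature 40 °C
- cedar: at 40 °C until 30 min, from then on at −20 °C

- target is meant together with its crystals
- solid, in amounts per volume of the solution: solid substrate, crystals
- constants are those at 40 °C; use the activation energies and enthalpies for any other temperature
- at the start none of the solid substrate is in solution
- what has only dissolved of solid substrate counts as not reacted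

- the best flask by amount of target, in percent of the solid substrate charged; "all alike" if 1.5 percentage points covers them all (alder / maple / larch / cedar / all alike)
- amount of target at the end, in percent of the solid substrate charged, alder
- amount of target at the end, in percent of the solid substrate charged, maple
- amount of target at the end, in percent of the solid substrate charged, larch
- amount of target at the end, in percent of the solid substrate charged, cedar

1. Apply the habit. Warming from −20 °C to 40 °C speeds the coupling by a factor of 140, so it picks larch. But the same warming speeds the step from intermediate to isomer of the product by 2300, which is more.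

2. Treat the coupling in larch as quick. Its pseudo-first-order constant at the start, 0.420 min⁻¹, is far larger than the dissolution coefficient 0.0247 min⁻¹. So take [starting material] as small and the feed as 0.272 mM min⁻¹.

3. Follow a target molecule in larch. It falls back to the intermediate in 4.31 min on average, and 38.6% of the intermediate goes on to the isomer, so it lasts 11.2 min. Call this the leak time: the mean time a target molecule lasts before it ends as isomer, which is the fall-back time divided by the share lost to the isomer.

4. Divide the batch time by the leak time. Larch gives 13.4, far above one, so reckon that target made early in larch has leaked to the isomer before the end, and do not trust the habit there.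

5. Repeat the sum at 10 °C for maple. The leak time becomes 23.3 h, longer than the batch, and the ratio is 0.107. So count the target in maple as kept.

6. Reckon the stock in larch as inflow times leak time. Feed times the share of intermediate going to target times 11.2 min gives 2.96% of the charge. This is my own figure, and I rank maple above larch.

7. Read the forecast. It names maple, with 0.05% in alder, 13.3% in maple, 3.8% in larch and 2.7% in cedar. Its grounds are that at 40 °C the target “bleeds through the intermediate to the strongly favoured isomer”. My larch figure is lower than its 3.8%.

The simulation gives maple as best, with 0.0547% in alder, 12.7% in maple, 3.47% in larch and 2.47% in cedar. Larch holds 3.47% of the charge as target beside 46.2% as isomer, after 13.4 leak times. In cedar, the leak time at −20 °C is 9200 h, far longer than the cold stretch of 120 min, and cedar's target reaches 6.82% after 25.0 h.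

(All constants are invented; the flask was simulated.)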